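## Retrosynthetic overview

- The route rests on the C11–C16 side chain. The E-trisubstituted C13=C14 alkene with its C13 methyl, the C15 carbinol and the adjoining 4-methylbutenolide ring (O, C16, C17, C18, C19) are traced back to a terminal C13≡C14 alkyne, AlMe3 and 3-methylfuran-2-carbaldehyde; the furan ring stands for the butenolide ring in reduced form.
- C13–CH3 and C14–C15 are made in one flask (methylalumination, aluminium-to-zinc relay, ligand-controlled aldehyde addition; sets 15S). The furan is then oxidised with singlet oxygen and the C16 ketone reduced under Felkin–Anh control (sets 16S) before lactonisation.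
- The alkyne comes from neoabietic acid. Rings A and B with C4, C5, C9 and C10 are taken from the pool, ozonolysis removes the isopropylidene carbons, and Eschenmoser–Tanabe fragmentation of the 8,14-epoxy-13-ketone opens ring C to give the C8 ketone and the C13≡C14 alkyne together.
- The C6 hydroxyl is brought in through the C6=C7 enone (α-epoxidation, SmI2). The C8 carbinol is built by methylenation, α-epoxidation and hydride opening.
- Ring order: rings A and B are present from the start, ring C is cleaved in step 4, the furan ring arrives with the aldehyde in step 13, and the lactone ring is closed last in step 16.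

Key step: step 13

Assumption: neoabietic acid [abieta-8(14),13(15)-dien-18-oic acid], a rosin acid offered as a pure compound by fine-chemical suppliers, is taken as the chiral-pool starting material, because its exocyclic C13=C15 bond allows the isopropyl carbons to be removed in a single ozonolysis.

Numbering used: decalin C1–C10 as in labdanes and podocarpanes; C11–C14 are the former ring C carbons; side chain C11–C15; furan/butenolide C16–C19, with C16 bonded to C15 and C19 the lactone carbonyl. In the podocarpane names, "18-oate" denotes the 4α ester. Carbons on C4, C8 and C10 are otherwise named by the ring atom that carries them.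

## Route

Step 1
Reactants: 1 neoabietic acid
Product: 2 methyl neoabietate
Conditions: MeI, K2CO3, DMF, rt
Reagents that add atoms: iodomethane, CI
Why: SN2 O-alkylation of the carboxylate esterifies the hindered C4 acid without touching the diene or any stereocentre.

Step 2
Reactants: 2 methyl neoabietate
Product: 4 methyl 13-oxopodocarp-8(14)-en-18-oate (tricyclic enone C8=C14–C13=O), via primary ozonide 3 (not isolated)
Conditions: O3 (1 equiv), CH2Cl2/MeOH, −78 °C; then Me2S, −78 °C → rt
Reagents that add atoms: ozone, [O-][O+]=O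
Why: Ozonolysis (Criegee mechanism) with one equivalent of ozone should take the tetrasubstituted exocyclic C13=C15 bond, the more electron-rich and exposed bond of the diene, and the enone that results is deactivated towards further ozone.

Step 3
Reactants: 4 methyl 13-oxopodocarp-8(14)-en-18-oate
Product: 5 methyl 8α,14α-epoxy-13-oxopodocarpan-18-oate
Conditions: 30% H2O2, NaOH, MeOH, 0 °C → rt
Reagents that add atoms: hydrogen peroxide, OO
Why: Weitz–Scheffer nucleophilic epoxidation, in which hydroperoxide should add to C8 from the α face away from the axial C10 methyl; either epoxide epimer would serve, since C8 and C14 both lose their configuration in step 4.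

Step 4
Reactants: 5 methyl 8α,14α-epoxy-13-oxopodocarpan-18-oate
Product: 7 methyl 8-oxo-8,14-secopodocarp-13-yn-18-oate (trans-decalin-8-one; 4α-CO2Me; 4β-Me; 10β-Me; 9β-but-3-yn-1-yl), via epoxy tosylhydrazone 6 (not isolated)
Conditions: TsNHNH2, CH2Cl2/AcOH (1:1), −20 °C → rt
Reagents that add atoms: none
Why: Eschenmoser–Tanabe fragmentation, in which the tosylhydrazone opens the epoxide at C14 to an azoalkene alkoxide whose collapse cuts the C8–C14 bond, expels dinitrogen and sulfinate, and leaves the C8 ketone and the terminal C13≡C14 alkyne with the C9 chain still equatorial.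

Step 5
Reactants: 7 methyl 8-oxo-8,14-secopodocarp-13-yn-18-oate
Product: 10 methyl 8-oxo-8,14-secopodocarp-6-en-13-yn-18-oate (C6=C7 enone), via 7α-phenylselanyl ketone 8 (not isolated), via selenoxide 9 (not isolated)
Conditions: LiN(SiMe3)2 (1.1 equiv), THF, −78 °C; PhSeBr, −78 °C; then 30% H2O2, pyridine, CH2Cl2, 0 °C → rt
Reagents that add atoms: none
Why: Kinetic deprotonation at the open C7 methylene (C9–H is tertiary and shielded, the ester has no α-hydrogen, and the amide base is too weak for the alkyne C–H), selenenylation and syn-elimination of the selenoxide (selenoxide elimination) towards C6, the only β-carbon that carries hydrogen.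

Step 6
Reactants: 10 C6=C7 enone
Product: 11 methyl 6α,7α-epoxy-8-oxo-8,14-secopodocarp-13-yn-18-oate
Conditions: 30% H2O2, NaOH, MeOH, 0 °C
Reagents that add atoms: hydrogen peroxide, OO
Why: Weitz–Scheffer epoxidation in which hydroperoxide should attack C6 from the α face, because the β face is closed by the syn-axial methyls on C4 and C10; this sets the C6–O bond α.

Step 7
Reactants: 11 6α,7α-epoxy ketone
Product: 12 methyl 6α-hydroxy-8-oxo-8,14-secopodocarp-13-yn-18-oate
Conditions: SmI2 (2.2 equiv), THF/MeOH, −78 °C
Reagents that add atoms: none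
Why: Reductive opening of an α,β-epoxy ketone by SmI2, in which electron transfer to the ketone cleaves only the C7–O bond, methanol protonates the enolate, and the C6 oxygen keeps its α (equatorial) configuration.

Step 8
Reactants: 12 6α-hydroxy ketone
Product: 13 methyl 6α-(triethylsilyloxy)-8-oxo-8,14-secopodocarp-13-yn-18-oate
Conditions: Et3SiOTf, 2,6-lutidine, CH2Cl2, −78 °C
Reagents that add atoms: triethylsilyl trifluoromethanesulfonate, CC[Si](CC)(CC)OS(=O)(=O)C(F)(F)F
Why: Silylation of the secondary alcohol by the triflate at −78 °C should outrun enol silylation and β-elimination, and it protects the aldol from the base of step 9.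

Step 9
Reactants: 13 6α-silyloxy ketone
Product: 14 methyl 6α-(triethylsilyloxy)-8-methylene-8,14-secopodocarp-13-yn-18-oate (exocyclic C8=CH2)
Conditions: Ph3PCH3Br (3 equiv), KOtBu (2.8 equiv), toluene, 0 °C; then 13, 0 → 50 °C
Reagents that add atoms: methyltriphenylphosphonium bromide, C[P+](c1ccccc1)(c1ccccc1)c1ccccc1.[Br-]
Why: Wittig methylenation with the ylide pre-formed from a deficit of base, so that no free alkoxide is left to isomerise the alkyne or expel the silyloxy group, while any epimerisation at C9 returns the equatorial chain.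

Step 10
Reactants: 14 8-methylene compound
Product: 15 8α-spiro-oxirane (epoxide oxygen α on C8, CH2 β; 6α-OSiEt3)
Conditions: mCPBA, NaHCO3, CH2Cl2, 0 °C
Reagents that add atoms: 3-chloroperoxybenzoic acid, OOC(=O)c1cccc(Cl)c1
Why: Prilezhaev epoxidation of the only alkene, in which the peracid should come from the α face because the axial C10 methyl covers the β face of C8; the alkyne is inert.

Step 11
Reactants: 15 8α-spiro-oxirane
Product: 16 methyl 6α-(triethylsilyloxy)-8α-hydroxy-8β-methyl-8,14-secopodocarp-13-yn-18-oate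
Conditions: LiEt3BH (1.5 equiv), THF, −40 → 0 °C
Reagents that add atoms: none
Why: SN2 opening of the 2,2-disubstituted epoxide by triethylborohydride at its primary carbon turns the β-CH2 into the β-methyl and leaves the α C8–O bond untouched, while the neopentyl-type ester flanked by the 6α-silyl ether is expected to react more slowly at low temperature.

Step 12
Reactants: 16 tertiary alcohol
Product: 17 methyl 6α,8α-bis(triethylsilyloxy)-8β-methyl-8,14-secopodocarp-13-yn-18-oate (decalin C13 alkyne)
Conditions: Et3SiOTf, 2,6-lutidine, CH2Cl2, 0 °C → rt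
Reagents that add atoms: triethylsilyl trifluoromethanesulfonate, CC[Si](CC)(CC)OS(=O)(=O)C(F)(F)F
Why: Triflate-driven silylation is strong enough for the tertiary C8 alcohol and removes the last free hydroxyl before the organometallic step.

Step 13
Reactants: 17 decalin C13 alkyne; 18 3-methylfuran-2-carbaldehyde
Product: 21 (13E,15S)-allylic 3-methylfuran-2-yl carbinol, via alkenyldimethylalane 19 (not isolated), via alkenyl(methyl)zinc 20 (not isolated)
Conditions: AlMe3 (3 equiv), Cp2ZrCl2 (0.25 equiv), CH2Cl2, 0 °C → rt; volatiles removed in vacuo; toluene, ZnMe2 (3 equiv), −40 °C; TEEDA (N,N,N′,N′-tetraethylethylenediamine), (−)-MIB [(2S)-3-exo-morpholinoisoborneol] (0.2 equiv); then 18, −40 → −10 °C; aq. NH4Cl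
Reagents that add atoms: trimethylaluminium, C[Al](C)C
Why: Proposed new method: zirconocene-catalysed syn addition of CH3–Al across the terminal alkyne (Negishi carboalumination) places the methyl on C13 and AlMe2 on C14, after removal of free AlMe3 the alkenyl group is passed to zinc by Al/Zn alkyl–alkenyl exchange with ZnMe2, and the methylzinc alkoxide of (−)-MIB then binds aldehyde 18 and the alkenyl(methyl)zinc in the usual six-membered bimetallic transition state, from which the sp2 group migrates to the carbonyl carbon with retention of the alkene geometry. The closest known reaction types are methylalumination of alkynes followed by addition of the alkenylmetal to aldehydes, and amino-alcohol-catalysed additions of alkenyl(alkyl)zincs, made by boron-to-zinc or zirconium-to-zinc exchange, to aromatic aldehydes; the aluminium-to-zinc relay under a chiral zinc catalyst is the untested link. No ring is closed. C15 is the only new stereocentre and is set by the ligand, which in the isoborneol amino alcohol series sends the migrating group to the Si face of aryl aldehydes and so should give 15S, while the decalin stereocentres lie five or more bonds away and are not expected to interfere. The E geometry of C13=C14 follows from the syn carbometallation with aluminium on the terminal carbon, the usual regiochemistry for an unbranched 1-alkyne. The step needs alkenyl over methyl transfer, secured by the higher migratory aptitude of sp2 carbon on zinc, and suppression of a racemic aluminium-promoted addition, for which regenerated AlMe3 is tied up as its TEEDA adduct and the aldehyde is added last at low temperature; the C4 ester has no α-hydrogen and is too hindered to be methylated, and the triethylsilyl ethers are inert to AlMe3.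

Step 14
Reactants: 21 (13E,15S)-allylic furyl carbinol
Product: 22 15-O-triethylsilyl ether of 21 (tris-silyl furan)
Conditions: Et3SiCl, imidazole, 4-(dimethylamino)pyridine (cat.), CH2Cl2, 0 °C → rt
Reagents that add atoms: chlorotriethylsilane, CC[Si](Cl)(CC)CC
Why: Silylation under basic conditions spares the acid-labile furyl allyl carbinol and blocks the C15 hydroxyl, so that the furan oxidation of step 15 cannot take the Achmatowicz course.

Step 15
Reactants: 22 tris-silyl furan
Product: 24 γ-hydroxybutenolide (C16 hemiketal; C19 lactone carbonyl; both C16 epimers), via furan endoperoxide 23 (not isolated)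
Conditions: O2, hν, 5,10,15,20-tetraphenylporphyrin (cat.), iPr2NEt, CH2Cl2, −78 °C
Reagents that add atoms: dioxygen, O=O
Why: [4+2] cycloaddition of singlet oxygen across furan C16 and C19, followed by Kornblum–DeLaMare opening of the endoperoxide by the hindered amine at C19–H (the only peroxide-bearing C–H), gives the C19 carbonyl; the 2,3-dialkylfuran should react much faster than the trisubstituted C13=C14 alkene at −78 °C.

Step 16
Reactants: 24 γ-hydroxybutenolide
Product: 27 (15S,16S)-tris(triethylsilyl) butenolide, via Z-keto acid 25 (not isolated), via Z-hydroxy acid 26 (not isolated)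
Conditions: NaBH4, CeCl3·7H2O, MeOH, −40 → 0 °C; then aq. citric acid (pH 3), rt
Reagents that add atoms: none
Why: The hydroxybutenolide opens in methanolic borohydride to the Z-keto carboxylate, Luche-type 1,2-reduction should follow the polar Felkin–Anh model (hydride anti to the bulky, non-chelating C15 silyloxy group) to give the 15,16-syn (16S) carbinol, and acidification closes the lactone ring by attack of the C16 hydroxyl on the cis carboxyl group.

Step 17
Reactants: 27 (15S,16S)-tris(triethylsilyl) butenolide
Product: 28 CNP0104474.1 (target)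
Conditions: HF·pyridine, pyridine, THF, 0 °C → rt
Reagents that add atoms: none
Why: Fluoride cleaves the secondary C6 and C15 and the tertiary C8 triethylsilyl ethers under buffered, weakly acidic conditions that should neither epimerise C16 of the butenolide nor ionise the allylic C15 carbinol.

## Compound list

1 | neoabietic acid [abieta-8(14),13(15)-dien-18-oic acid] | OC(=O)[C@]1(C)CCC[C@@]2(C)[C@H]1CCC3=CC(=C(C)C)CC[C@@H]32 | starting material
2 | methyl neoabietate | COC(=O)[C@]1(C)CCC[C@@]2(C)[C@H]1CCC3=CC(=C(C)C)CC[C@@H]32 | intermediate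
3 | primary ozonide of 2 (1,2,3-trioxolane across C13 and C15) | COC(=O)[C@]1(C)CCC[C@@]2(C)[C@H]1CCC3=CC4(OOOC4(C)C)CC[C@@H]32 | intermediate (not isolated)
4 | methyl 13-oxopodocarp-8(14)-en-18-oate | COC(=O)[C@]1(C)CCC[C@@]2(C)[C@H]1CCC3=CC(=O)CC[C@@H]32 | intermediate
5 | methyl 8α,14α-epoxy-13-oxopodocarpan-18-oate | COC(=O)[C@]1(C)CCC[C@@]2(C)[C@H]1CC[C@@]34O[C@H]4C(=O)CC[C@@H]32 | intermediate
6 | 13-(p-toluenesulfonyl)hydrazone of 5 | COC(=O)[C@]1(C)CCC[C@@]2(C)[C@H]1CC[C@@]34O[C@H]4C(=NNS(=O)(=O)c5ccc(C)cc5)CC[C@@H]32 | intermediate (not isolated)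
7 | methyl 8-oxo-8,14-secopodocarp-13-yn-18-oate (decalin-8-one with 9β-but-3-yn-1-yl chain) | COC(=O)[C@]1(C)CCC[C@@]2(C)[C@H]1CCC(=O)[C@@H]2CCC#C | intermediate
8 | 7α-phenylselanyl derivative of 7 | COC(=O)[C@]1(C)CCC[C@@]2(C)[C@H]1C[C@@H]([Se]c3ccccc3)C(=O)[C@@H]2CCC#C | intermediate (not isolated)
9 | selenoxide of 8 | COC(=O)[C@]1(C)CCC[C@@]2(C)[C@H]1C[C@@H]([Se](=O)c3ccccc3)C(=O)[C@@H]2CCC#C | intermediate (not isolated)
10 | methyl 8-oxo-8,14-secopodocarp-6-en-13-yn-18-oate | COC(=O)[C@]1(C)CCC[C@@]2(C)[C@H]1C=CC(=O)[C@@H]2CCC#C | intermediate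
11 | methyl 6α,7α-epoxy-8-oxo-8,14-secopodocarp-13-yn-18-oate | COC(=O)[C@]1(C)CCC[C@@]2(C)[C@H]1[C@H]3O[C@H]3C(=O)[C@@H]2CCC#C | intermediate
12 | methyl 6α-hydroxy-8-oxo-8,14-secopodocarp-13-yn-18-oate | COC(=O)[C@]1(C)CCC[C@@]2(C)[C@H]1[C@@H](O)CC(=O)[C@@H]2CCC#C | intermediate
13 | methyl 6α-(triethylsilyloxy)-8-oxo-8,14-secopodocarp-13-yn-18-oate | COC(=O)[C@]1(C)CCC[C@@]2(C)[C@H]1[C@@H](O[Si](CC)(CC)CC)CC(=O)[C@@H]2CCC#C | intermediate
14 | methyl 6α-(triethylsilyloxy)-8-methylene-8,14-secopodocarp-13-yn-18-oate | COC(=O)[C@]1(C)CCC[C@@]2(C)[C@H]1[C@@H](O[Si](CC)(CC)CC)CC(=C)[C@@H]2CCC#C | intermediate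
15 | 8α-spiro-oxirane of 14 (oxygen α, CH2 β) | COC(=O)[C@]1(C)CCC[C@@]2(C)[C@H]1[C@@H](O[Si](CC)(CC)CC)C[C@]3(CO3)[C@@H]2CCC#C | intermediate
16 | methyl 6α-(triethylsilyloxy)-8α-hydroxy-8β-methyl-8,14-secopodocarp-13-yn-18-oate | COC(=O)[C@]1(C)CCC[C@@]2(C)[C@H]1[C@@H](O[Si](CC)(CC)CC)C[C@@](C)(O)[C@@H]2CCC#C | intermediate
17 | methyl 6α,8α-bis(triethylsilyloxy)-8β-methyl-8,14-secopodocarp-13-yn-18-oate (decalin C13 alkyne) | COC(=O)[C@]1(C)CCC[C@@]2(C)[C@H]1[C@@H](O[Si](CC)(CC)CC)C[C@@](C)(O[Si](CC)(CC)CC)[C@@H]2CCC#C | intermediate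
18 | 3-methylfuran-2-carbaldehyde | Cc1ccoc1C=O | starting material
19 | (E)-alkenyldimethylalane (CH3 on C13, AlMe2 on C14) | COC(=O)[C@]1(C)CCC[C@@]2(C)[C@H]1[C@@H](O[Si](CC)(CC)CC)C[C@@](C)(O[Si](CC)(CC)CC)[C@@H]2CC/C(C)=C/[Al](C)C | intermediate (not isolated)
20 | (E)-alkenyl(methyl)zinc | COC(=O)[C@]1(C)CCC[C@@]2(C)[C@H]1[C@@H](O[Si](CC)(CC)CC)C[C@@](C)(O[Si](CC)(CC)CC)[C@@H]2CC/C(C)=C/[Zn]C | intermediate (not isolated)
21 | (13E,15S)-allylic 3-methylfuran-2-yl carbinol, 6,8-bis(triethylsilyl) ether | COC(=O)[C@]1(C)CCC[C@@]2(C)[C@H]1[C@@H](O[Si](CC)(CC)CC)C[C@@](C)(O[Si](CC)(CC)CC)[C@@H]2CC/C(C)=C/[C@H](O)c1occc1C | intermediate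
22 | 15-O-triethylsilyl ether of 21 | COC(=O)[C@]1(C)CCC[C@@]2(C)[C@H]1[C@@H](O[Si](CC)(CC)CC)C[C@@](C)(O[Si](CC)(CC)CC)[C@@H]2CC/C(C)=C/[C@H](O[Si](CC)(CC)CC)c1occc1C | intermediate
23 | furan endoperoxide of 22 (O–O across C16 and C19) | COC(=O)[C@]1(C)CCC[C@@]2(C)[C@H]1[C@@H](O[Si](CC)(CC)CC)C[C@@](C)(O[Si](CC)(CC)CC)[C@@H]2CC/C(C)=C/[C@H](O[Si](CC)(CC)CC)C12OOC(O1)C=C2C | intermediate (not isolated)
24 | γ-hydroxybutenolide (16-hydroxy-17-methyl, C19 carbonyl) | COC(=O)[C@]1(C)CCC[C@@]2(C)[C@H]1[C@@H](O[Si](CC)(CC)CC)C[C@@](C)(O[Si](CC)(CC)CC)[C@@H]2CC/C(C)=C/[C@H](O[Si](CC)(CC)CC)C1(O)OC(=O)C=C1C | intermediate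
25 | (Z)-16-oxo-17-en-19-oic acid (ring-opened form of 24) | COC(=O)[C@]1(C)CCC[C@@]2(C)[C@H]1[C@@H](O[Si](CC)(CC)CC)C[C@@](C)(O[Si](CC)(CC)CC)[C@@H]2CC/C(C)=C/[C@H](O[Si](CC)(CC)CC)C(=O)/C(C)=C\C(=O)O | intermediate (not isolated)
26 | (Z,16S)-16-hydroxy-17-en-19-oic acid | COC(=O)[C@]1(C)CCC[C@@]2(C)[C@H]1[C@@H](O[Si](CC)(CC)CC)C[C@@](C)(O[Si](CC)(CC)CC)[C@@H]2CC/C(C)=C/[C@H](O[Si](CC)(CC)CC)[C@@H](O)/C(C)=C\C(=O)O | intermediate (not isolated)
27 | (15S,16S)-6,8,15-tris(triethylsilyl) butenolide | COC(=O)[C@]1(C)CCC[C@@]2(C)[C@H]1[C@@H](O[Si](CC)(CC)CC)C[C@@](C)(O[Si](CC)(CC)CC)[C@@H]2CC/C(C)=C/[C@H](O[Si](CC)(CC)CC)[C@H]1OC(=O)C=C1C | intermediate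
28 | CNP0104474.1 | COC(=O)[C@]1(C)CCC[C@@]2(C)[C@H]1[C@@H](O)C[C@@](C)(O)[C@@H]2CC/C(C)=C/[C@H](O)[C@H]1OC(=O)C=C1C | target

## Step count and risks

Total step count: 17. Longest linear sequence: 17 steps (1 to 28); aldehyde 18 is used as purchased.

Steps most likely to fail:

1. Step 13 (proposed new method). The alkenyl group may not pass cleanly from aluminium to zinc. Aluminium species may carry a racemic addition that erodes the C15 configuration. Methyl may transfer in place of the alkenyl group. The fallback separates the two events and uses known reaction types. It sets out from 17: the same Cp2ZrCl2-catalysed methylalumination is quenched with iodine (THF, −30 °C) to give the (E)-alkenyl iodide F1. Iodine–lithium exchange (t-BuLi, Et2O, −78 °C, faster than attack at the hindered ester) and transmetalation with ZnBr2 give an alkenylzinc free of aluminium. With the lithium halides sequestered by TEEDA, the (−)-MIB-catalysed addition to 18 should deliver the same carbinol, and the route is rejoined at 21.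

2. Step 11. Chemoselectivity may be lost through hydride attack on the C4 ester alongside, or in place of, epoxide opening. The fallback avoids hydride and bypasses 15. It sets out from 14: Mukaiyama hydration (Mn(dpm)3 [tris(2,2,6,6-tetramethylheptane-3,5-dionato)manganese] cat., PhSiH3, O2, iPrOH/CH2Cl2, 0 °C) forms the tertiary C8 radical by hydrogen-atom transfer to the 1,1-disubstituted alkene (the alkyne is a poor acceptor). Oxygen should trap it from the α face, away from the axial C10 methyl, to give the 8α-hydroperoxide F2. This is reduced in the same flask with PPh3, and the route is rejoined at 16.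

3. Step 16. Facial selectivity in the hydride addition to the C16 ketone may be poor, or conjugate reduction of the ene-dicarbonyl may compete. The fallback replaces substrate control by reagent control on an acyclic ester. It sets out from 24: the open keto-acid tautomer is esterified (Me3SiCHN2, MeOH/toluene) to the methyl (Z)-keto ester F3. Corey–Bakshi–Shibata reduction follows, with (S)-Me-CBS [(S)-1-methyl-3,3-diphenyltetrahydro-1H,3H-pyrrolo[1,2-c][1,3,2]oxazaborole] and BH3·SMe2 at −40 °C. This enantiomer is the expected one if the unsaturated arm counts as the large group; the choice is to be confirmed on a small scale. The reduction gives the (16S)-hydroxy ester F4, which lactonises with pyridinium p-toluenesulfonate, and the route is rejoined at 27.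

## Further compounds

F1 | step 13 | (E)-alkenyl iodide (CH3 on C13, iodine on C14) | COC(=O)[C@]1(C)CCC[C@@]2(C)[C@H]1[C@@H](O[Si](CC)(CC)CC)C[C@@](C)(O[Si](CC)(CC)CC)[C@@H]2CC/C(C)=C/I
F2 | step 11 | 8α-hydroperoxide (6α-OSiEt3, 8β-methyl) | COC(=O)[C@]1(C)CCC[C@@]2(C)[C@H]1[C@@H](O[Si](CC)(CC)CC)C[C@@](C)(OO)[C@@H]2CCC#C
F3 | step 16 | methyl (Z)-16-oxo-17-en-19-oate | COC(=O)[C@]1(C)CCC[C@@]2(C)[C@H]1[C@@H](O[Si](CC)(CC)CC)C[C@@](C)(O[Si](CC)(CC)CC)[C@@H]2CC/C(C)=C/[C@H](O[Si](CC)(CC)CC)C(=O)/C(C)=C\C(=O)OC
F4 | step 16 | methyl (Z,16S)-16-hydroxy-17-en-19-oate | COC(=O)[C@]1(C)CCC[C@@]2(C)[C@H]1[C@@H](O[Si](CC)(CC)CC)C[C@@](C)(O[Si](CC)(CC)CC)[C@@H]2CC/C(C)=C/[C@H](O[Si](CC)(CC)CC)[C@@H](O)/C(C)=C\C(=O)OC
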